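**Retrosynthetic overview**
1. Target ⇒ global desilylation, then ester C–O disconnection to the tetrahydrofuran primary alcohol 21 and O‑TBS p‑coumaric acid 24.
2. Tetrahydrofuran ring ⇒ O1–C5 bond (primary tosylate displaced by the benzylic hydroxyl, C2 untouched) ⇒ diol 18 ⇒ trans α‑benzyl γ‑lactone 17.
3. 17 ⇒ benzylic C–C bond at C4: lactone enolate alkylation with bromide 15, anti to the two cis substituents.
4. cis γ‑aryl β‑carboxy lactone ⇒ ArCH–CH bond (future C2–C3): auxiliary‑controlled anti‑aldol of succinyl imide 6 with aldehyde 2, which sets both centres (key step).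
5. Ring order: γ‑lactone closed in step 3, opened in step 10, tetrahydrofuran closed in step 11; the three benzene rings are bought (vanillin twice, p‑coumaric acid).

Assumption: the SMILES is taken literally, i.e. (2S,3S,4R) on the oxolane, with 2‑aryl and 3‑CH2O cis and 3‑CH2O and 4‑benzyl trans.

**Route**

Step 1
Reactants: 1 vanillin
Product: 2 3-methoxy-4-(triisopropylsilyloxy)benzaldehyde
Conditions: TIPSCl (1.2 equiv), imidazole (2.5 equiv), DMF, 0 °C → rt
Reagents that add atoms: chlorotriisopropylsilane (TIPSCl), CC(C)[Si](Cl)(C(C)C)C(C)C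
Why: Imidazole‑promoted O‑silylation of the phenol gives an aryl TIPS ether that tolerates the mild base, hydride and mild acid of the later steps and is removed by fluoride at the end.

Step 2
Reactants: 3 (S)-4-benzyl-1,3-oxazolidin-2-one; 4 methyl 4-chloro-4-oxobutanoate
Product: 6 methyl 4-[(4S)-4-benzyl-2-oxo-1,3-oxazolidin-3-yl]-4-oxobutanoate, via N-lithio oxazolidinone 5 (not isolated)
Conditions: n-BuLi (1.05 equiv), THF, −78 °C; then 4, −78 → 0 °C
Reagents that add atoms: none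
Why: N‑acylation of the lithiated Evans oxazolidinone by the acid chloride is fast and clean, and the ester end of the succinate is untouched.

Step 3
Reactants: 6 methyl 4-[(4S)-4-benzyl-2-oxo-1,3-oxazolidin-3-yl]-4-oxobutanoate; 2 3-methoxy-4-(triisopropylsilyloxy)benzaldehyde
Product: 9 (4S)-4-benzyl-3-{(2S,3R)-2-[3-methoxy-4-(triisopropylsilyloxy)phenyl]-5-oxooxolane-3-carbonyl}-1,3-oxazolidin-2-one, via TMS ether 7 (not isolated), via hydroxy ester 8 (not isolated)
Conditions: MgCl2 (0.2 equiv), Et3N (2 equiv), TMSCl (1.5 equiv), EtOAc, rt, 24 h; then MeOH, TFA (cat.), 0 °C; then PPTS (cat.), PhMe, 60 °C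
Reagents that add atoms: none
Why: MgCl2‑catalysed direct anti‑aldol of the Evans imide, in which the magnesium‑chelated Z‑enolate (formed only next to the imide carbonyl) is attacked on the face opposite the 4‑benzyl group through a boat‑like transition state to give the (3R,4S) anti adduct, whose freed benzylic hydroxyl then lactonises onto the methyl ester to place aryl and acyl cis on the γ‑lactone.

Step 4
Reactants: 9 (4S)-4-benzyl-3-{(2S,3R)-2-[3-methoxy-4-(triisopropylsilyloxy)phenyl]-5-oxooxolane-3-carbonyl}-1,3-oxazolidin-2-one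
Product: 11 (2S,3R)-2-[3-methoxy-4-(triisopropylsilyloxy)phenyl]-5-oxooxolane-3-carboxylic acid, via peroxy acid 10 (not isolated)
Conditions: LiOH (2 equiv), 30% H2O2 (4 equiv), THF/H2O 3:1, 0 °C, 1 h; then aq. Na2SO3; then 1 M HCl to pH 2–3, 0 °C
Reagents that add atoms: hydrogen peroxide, OO
Why: Hydroperoxide cleaves the exocyclic imide carbonyl selectively (Evans auxiliary removal) at 0 °C without epimerising the α‑centre, and any lactone opened by hydroxide recloses on acidification because only the γ‑lactone is possible.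

Step 5
Reactants: 11 (2S,3R)-2-[3-methoxy-4-(triisopropylsilyloxy)phenyl]-5-oxooxolane-3-carboxylic acid
Product: 12 (4S,5S)-4-(hydroxymethyl)-5-[3-methoxy-4-(triisopropylsilyloxy)phenyl]oxolan-2-one
Conditions: BH3·SMe2 (2 equiv), THF, 0 °C → rt; MeOH quench; crude used directly in step 6
Reagents that add atoms: none
Why: Chemoselective borane reduction of the carboxylic acid (via the acyloxyborane) leaves the lactone intact, and the neutral work‑up with immediate silylation forestalls translactonisation of the cis hydroxymethyl lactone.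

Step 6
Reactants: 12 (4S,5S)-4-(hydroxymethyl)-5-[3-methoxy-4-(triisopropylsilyloxy)phenyl]oxolan-2-one
Product: 13 (4S,5S)-4-[(tert-butyldimethylsilyloxy)methyl]-5-[3-methoxy-4-(triisopropylsilyloxy)phenyl]oxolan-2-one
Conditions: TBSCl (1.2 equiv), imidazole (2.5 equiv), CH2Cl2, 0 °C → rt
Reagents that add atoms: tert-butylchlorodimethylsilane (TBSCl), CC(C)(C)[Si](C)(C)Cl
Why: Silylation of the primary alcohol locks the lactone regiochemistry and gives an alkyl TBS ether that can later be removed by mild acid while the aryl TIPS ethers stay.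

Step 7
Reactants: 2 3-methoxy-4-(triisopropylsilyloxy)benzaldehyde
Product: 14 [3-methoxy-4-(triisopropylsilyloxy)phenyl]methanol
Conditions: NaBH4 (1 equiv), MeOH, 0 °C; aqueous work-up
Reagents that add atoms: none
Why: Borohydride reduction of the aromatic aldehyde to the benzylic alcohol is quantitative and does not touch the aryl silyl ether at 0 °C.

Step 8
Reactants: 14 [3-methoxy-4-(triisopropylsilyloxy)phenyl]methanol
Product: 15 [4-(bromomethyl)-2-methoxyphenoxy]triisopropylsilane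
Conditions: CBr4 (1.3 equiv), PPh3 (1.3 equiv), CH2Cl2, 0 °C; short silica plug, used the same day
Reagents that add atoms: tetrabromomethane, BrC(Br)(Br)Br
Why: Appel bromination converts the benzylic alcohol to the bromide under neutral conditions that spare the silyl ether.

Step 9
Reactants: 13 (4S,5S)-4-[(tert-butyldimethylsilyloxy)methyl]-5-[3-methoxy-4-(triisopropylsilyloxy)phenyl]oxolan-2-one; 15 [4-(bromomethyl)-2-methoxyphenoxy]triisopropylsilane
Product: 17 (3R,4S,5S)-4-[(tert-butyldimethylsilyloxy)methyl]-3-[3-methoxy-4-(triisopropylsilyloxy)benzyl]-5-[3-methoxy-4-(triisopropylsilyloxy)phenyl]oxolan-2-one, via lithium enolate 16 (not isolated)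
Conditions: LiN(SiMe3)2 (1.1 equiv), THF, −78 °C, 45 min; then 15 (1.3 equiv), DMPU, −78 → −40 °C
Reagents that add atoms: none
Why: SN2 alkylation of the lactone enolate by the reactive benzylic bromide occurs on the face opposite the cis C4 silyloxymethyl and C5 aryl groups, setting the new C3 centre trans to C4 (3R).

Step 10
Reactants: 17 (3R,4S,5S)-4-[(tert-butyldimethylsilyloxy)methyl]-3-[3-methoxy-4-(triisopropylsilyloxy)benzyl]-5-[3-methoxy-4-(triisopropylsilyloxy)phenyl]oxolan-2-one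
Product: 18 (1S,2S,3R)-2-[(tert-butyldimethylsilyloxy)methyl]-3-[3-methoxy-4-(triisopropylsilyloxy)benzyl]-1-[3-methoxy-4-(triisopropylsilyloxy)phenyl]butane-1,4-diol
Conditions: LiBH4 (3 equiv), THF, 0 °C → rt; aqueous work-up
Reagents that add atoms: none
Why: Lithium borohydride reduces the lactone to the 1,4‑diol without epimerising the α‑centre and without attacking alkyl or aryl silyl ethers.

Step 11
Reactants: 18 (1S,2S,3R)-2-[(tert-butyldimethylsilyloxy)methyl]-3-[3-methoxy-4-(triisopropylsilyloxy)benzyl]-1-[3-methoxy-4-(triisopropylsilyloxy)phenyl]butane-1,4-diol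
Product: 20 tert-butyl{[(2S,3S,4R)-4-[3-methoxy-4-(triisopropylsilyloxy)benzyl]-2-[3-methoxy-4-(triisopropylsilyloxy)phenyl]oxolan-3-yl]methoxy}dimethylsilane, via primary tosylate 19 (not isolated)
Conditions: TsCl (1.15 equiv), Et3N (4 equiv), DMAP (0.1 equiv), CH2Cl2, 0 °C → rt, then 40 °C until 19 is consumed
Reagents that add atoms: none
Why: Selective sulfonylation of the unhindered primary alcohol followed by intramolecular Williamson etherification (5‑exo‑tet SN2 at the primary carbon) closes the tetrahydrofuran without breaking the benzylic C–O bond, so the (S) benzylic centre and the 2,3‑cis relationship are retained.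

Step 12
Reactants: 20 tert-butyl{[(2S,3S,4R)-4-[3-methoxy-4-(triisopropylsilyloxy)benzyl]-2-[3-methoxy-4-(triisopropylsilyloxy)phenyl]oxolan-3-yl]methoxy}dimethylsilane
Product: 21 [(2S,3S,4R)-4-[3-methoxy-4-(triisopropylsilyloxy)benzyl]-2-[3-methoxy-4-(triisopropylsilyloxy)phenyl]oxolan-3-yl]methanol
Conditions: PPTS (0.3 equiv), MeOH, rt
Reagents that add atoms: none
Why: Mild acid‑catalysed methanolysis removes the primary alkyl TBS ether while aryl TIPS ethers are inert to acid and PPTS is too weak to ionise the benzylic C2–O bond.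

Step 13
Reactants: 22 (E)-3-(4-hydroxyphenyl)prop-2-enoic acid (p-coumaric acid)
Product: 24 (E)-3-[4-(tert-butyldimethylsilyloxy)phenyl]prop-2-enoic acid, via bis-silyl coumarate 23 (not isolated)
Conditions: TBSCl (2.3 equiv), imidazole (4.5 equiv), DMF, rt; then AcOH/THF/H2O 3:1:1, rt
Reagents that add atoms: tert-butylchlorodimethylsilane (TBSCl), CC(C)(C)[Si](C)(C)Cl
Why: Exhaustive silylation followed by selective hydrolysis of the far more labile silyl ester leaves the phenol protected and the acid free.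

Step 14
Reactants: 21 [(2S,3S,4R)-4-[3-methoxy-4-(triisopropylsilyloxy)benzyl]-2-[3-methoxy-4-(triisopropylsilyloxy)phenyl]oxolan-3-yl]methanol; 24 (E)-3-[4-(tert-butyldimethylsilyloxy)phenyl]prop-2-enoic acid
Product: 25 [(2S,3S,4R)-4-[3-methoxy-4-(triisopropylsilyloxy)benzyl]-2-[3-methoxy-4-(triisopropylsilyloxy)phenyl]oxolan-3-yl]methyl (E)-3-[4-(tert-butyldimethylsilyloxy)phenyl]prop-2-enoate
Conditions: DCC (1.4 equiv), DMAP (0.2 equiv), CH2Cl2, 0 °C → rt
Reagents that add atoms: none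
Why: Steglich esterification of the only free hydroxyl under neutral conditions keeps the E‑alkene geometry and the acid‑sensitive cis 2‑aryl tetrahydrofuran intact.

Step 15
Reactants: 25 [(2S,3S,4R)-4-[3-methoxy-4-(triisopropylsilyloxy)benzyl]-2-[3-methoxy-4-(triisopropylsilyloxy)phenyl]oxolan-3-yl]methyl (E)-3-[4-(tert-butyldimethylsilyloxy)phenyl]prop-2-enoate
Product: 26 [(2S,3S,4R)-4-(4-hydroxy-3-methoxybenzyl)-2-(4-hydroxy-3-methoxyphenyl)oxolan-3-yl]methyl (E)-3-(4-hydroxyphenyl)prop-2-enoate (CNP0119373.2)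
Conditions: Bu4NF (3.5 equiv), AcOH (4 equiv), THF, 0 °C → rt
Reagents that add atoms: none
Why: Fluoride‑mediated cleavage of the three aryl silyl ethers, buffered with acetic acid so that no free phenoxide attacks the cinnamate ester or opens the 2‑aryl tetrahydrofuran, releases the target without touching any stereocentre or the alkene.

**Compound list**
1 | vanillin (4-hydroxy-3-methoxybenzaldehyde) | COc1cc(C=O)ccc1O | starting material
2 | 3-methoxy-4-(triisopropylsilyloxy)benzaldehyde | COc1cc(C=O)ccc1O[Si](C(C)C)(C(C)C)C(C)C | intermediate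
3 | (S)-4-benzyl-1,3-oxazolidin-2-one | O=C1N[C@@H](Cc2ccccc2)CO1 | starting material
4 | methyl 4-chloro-4-oxobutanoate | COC(=O)CCC(Cl)=O | starting material
5 | lithium (S)-4-benzyl-2-oxo-1,3-oxazolidin-3-ide (N-lithio oxazolidinone) | [Li]N1[C@@H](Cc2ccccc2)COC1=O | intermediate
6 | methyl 4-[(4S)-4-benzyl-2-oxo-1,3-oxazolidin-3-yl]-4-oxobutanoate | COC(=O)CCC(=O)N1[C@@H](Cc2ccccc2)COC1=O | intermediate
7 | methyl (3R,4S)-3-[(4S)-4-benzyl-2-oxo-1,3-oxazolidine-3-carbonyl]-4-[3-methoxy-4-(triisopropylsilyloxy)phenyl]-4-(trimethylsilyloxy)butanoate (TMS ether) | COC(=O)C[C@@H](C(=O)N1[C@@H](Cc2ccccc2)COC1=O)[C@H](O[Si](C)(C)C)c1ccc(O[Si](C(C)C)(C(C)C)C(C)C)c(OC)c1 | intermediate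
8 | methyl (3R,4S)-3-[(4S)-4-benzyl-2-oxo-1,3-oxazolidine-3-carbonyl]-4-hydroxy-4-[3-methoxy-4-(triisopropylsilyloxy)phenyl]butanoate (hydroxy ester) | COC(=O)C[C@@H](C(=O)N1[C@@H](Cc2ccccc2)COC1=O)[C@H](O)c1ccc(O[Si](C(C)C)(C(C)C)C(C)C)c(OC)c1 | intermediate
9 | (4S)-4-benzyl-3-{(2S,3R)-2-[3-methoxy-4-(triisopropylsilyloxy)phenyl]-5-oxooxolane-3-carbonyl}-1,3-oxazolidin-2-one | O=C1O[C@H](c2ccc(O[Si](C(C)C)(C(C)C)C(C)C)c(OC)c2)[C@@H](C1)C(=O)N1[C@@H](Cc2ccccc2)COC1=O | intermediate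
10 | (2S,3R)-2-[3-methoxy-4-(triisopropylsilyloxy)phenyl]-5-oxooxolane-3-carboperoxoic acid (peroxy acid) | O=C1O[C@H](c2ccc(O[Si](C(C)C)(C(C)C)C(C)C)c(OC)c2)[C@@H](C1)C(=O)OO | intermediate
11 | (2S,3R)-2-[3-methoxy-4-(triisopropylsilyloxy)phenyl]-5-oxooxolane-3-carboxylic acid | O=C1O[C@H](c2ccc(O[Si](C(C)C)(C(C)C)C(C)C)c(OC)c2)[C@@H](C1)C(=O)O | intermediate
12 | (4S,5S)-4-(hydroxymethyl)-5-[3-methoxy-4-(triisopropylsilyloxy)phenyl]oxolan-2-one | O=C1O[C@H](c2ccc(O[Si](C(C)C)(C(C)C)C(C)C)c(OC)c2)[C@@H](C1)CO | intermediate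
13 | (4S,5S)-4-[(tert-butyldimethylsilyloxy)methyl]-5-[3-methoxy-4-(triisopropylsilyloxy)phenyl]oxolan-2-one | O=C1O[C@H](c2ccc(O[Si](C(C)C)(C(C)C)C(C)C)c(OC)c2)[C@@H](C1)CO[Si](C)(C)C(C)(C)C | intermediate
14 | [3-methoxy-4-(triisopropylsilyloxy)phenyl]methanol | COc1cc(CO)ccc1O[Si](C(C)C)(C(C)C)C(C)C | intermediate
15 | [4-(bromomethyl)-2-methoxyphenoxy]triisopropylsilane | COc1cc(CBr)ccc1O[Si](C(C)C)(C(C)C)C(C)C | intermediate
16 | lithium enolate of 13 (lithium (4S,5S)-4-[(tert-butyldimethylsilyloxy)methyl]-5-aryl-4,5-dihydrofuran-2-olate) | [Li]OC1=C[C@@H](CO[Si](C)(C)C(C)(C)C)[C@@H](c2ccc(O[Si](C(C)C)(C(C)C)C(C)C)c(OC)c2)O1 | intermediate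
17 | (3R,4S,5S)-4-[(tert-butyldimethylsilyloxy)methyl]-3-[3-methoxy-4-(triisopropylsilyloxy)benzyl]-5-[3-methoxy-4-(triisopropylsilyloxy)phenyl]oxolan-2-one | COc1cc(C[C@H]2C(=O)O[C@H](c3ccc(O[Si](C(C)C)(C(C)C)C(C)C)c(OC)c3)[C@@H]2CO[Si](C)(C)C(C)(C)C)ccc1O[Si](C(C)C)(C(C)C)C(C)C | intermediate
18 | (1S,2S,3R)-2-[(tert-butyldimethylsilyloxy)methyl]-3-[3-methoxy-4-(triisopropylsilyloxy)benzyl]-1-[3-methoxy-4-(triisopropylsilyloxy)phenyl]butane-1,4-diol | COc1cc(C[C@@H](CO)[C@@H](CO[Si](C)(C)C(C)(C)C)[C@H](O)c2ccc(O[Si](C(C)C)(C(C)C)C(C)C)c(OC)c2)ccc1O[Si](C(C)C)(C(C)C)C(C)C | intermediate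
19 | (2R,3S,4S)-3-[(tert-butyldimethylsilyloxy)methyl]-4-hydroxy-2-[3-methoxy-4-(triisopropylsilyloxy)benzyl]-4-[3-methoxy-4-(triisopropylsilyloxy)phenyl]butyl 4-methylbenzenesulfonate (primary tosylate) | COc1cc(C[C@@H](COS(=O)(=O)c2ccc(C)cc2)[C@@H](CO[Si](C)(C)C(C)(C)C)[C@H](O)c2ccc(O[Si](C(C)C)(C(C)C)C(C)C)c(OC)c2)ccc1O[Si](C(C)C)(C(C)C)C(C)C | intermediate
20 | tert-butyl{[(2S,3S,4R)-4-[3-methoxy-4-(triisopropylsilyloxy)benzyl]-2-[3-methoxy-4-(triisopropylsilyloxy)phenyl]oxolan-3-yl]methoxy}dimethylsilane | COc1cc(C[C@H]2CO[C@H](c3ccc(O[Si](C(C)C)(C(C)C)C(C)C)c(OC)c3)[C@@H]2CO[Si](C)(C)C(C)(C)C)ccc1O[Si](C(C)C)(C(C)C)C(C)C | intermediate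
21 | [(2S,3S,4R)-4-[3-methoxy-4-(triisopropylsilyloxy)benzyl]-2-[3-methoxy-4-(triisopropylsilyloxy)phenyl]oxolan-3-yl]methanol | COc1cc(C[C@H]2CO[C@H](c3ccc(O[Si](C(C)C)(C(C)C)C(C)C)c(OC)c3)[C@@H]2CO)ccc1O[Si](C(C)C)(C(C)C)C(C)C | intermediate
22 | (E)-3-(4-hydroxyphenyl)prop-2-enoic acid (p-coumaric acid) | OC(=O)/C=C/c1ccc(O)cc1 | starting material
23 | tert-butyldimethylsilyl (E)-3-[4-(tert-butyldimethylsilyloxy)phenyl]prop-2-enoate (bis-silyl coumarate) | CC(C)(C)[Si](C)(C)OC(=O)/C=C/c1ccc(O[Si](C)(C)C(C)(C)C)cc1 | intermediate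
24 | (E)-3-[4-(tert-butyldimethylsilyloxy)phenyl]prop-2-enoic acid | OC(=O)/C=C/c1ccc(O[Si](C)(C)C(C)(C)C)cc1 | intermediate
25 | [(2S,3S,4R)-4-[3-methoxy-4-(triisopropylsilyloxy)benzyl]-2-[3-methoxy-4-(triisopropylsilyloxy)phenyl]oxolan-3-yl]methyl (E)-3-[4-(tert-butyldimethylsilyloxy)phenyl]prop-2-enoate | COc1cc(C[C@H]2CO[C@H](c3ccc(O[Si](C(C)C)(C(C)C)C(C)C)c(OC)c3)[C@@H]2COC(=O)/C=C/c2ccc(O[Si](C)(C)C(C)(C)C)cc2)ccc1O[Si](C(C)C)(C(C)C)C(C)C | intermediate
26 | [(2S,3S,4R)-4-(4-hydroxy-3-methoxybenzyl)-2-(4-hydroxy-3-methoxyphenyl)oxolan-3-yl]methyl (E)-3-(4-hydroxyphenyl)prop-2-enoate | COc1cc(C[C@H]2CO[C@H](c3ccc(O)c(OC)c3)[C@@H]2COC(=O)/C=C/c2ccc(O)cc2)ccc1O | target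

**Summary**
Total step count: 15.
Longest linear sequence: 11 steps (1, 3, 4, 5, 6, 9, 10, 11, 12, 14, 15, from vanillin; the same length from oxazolidinone 3 via step 2).

**Steps most likely to fail, with fallbacks**

Step 3 (anti‑aldol and lactonisation). The magnesium‑catalysed anti‑aldol is well established for simple acyl imides and aromatic aldehydes, but the ester‑bearing succinyl imide with an electron‑rich aldehyde may give low conversion or a poor anti/syn ratio. The fallback makes the same C–C bond by enamine catalysis and sets out from aldehyde 2. Commercial methyl 4-oxobutanoate (COC(=O)CCC=O) is added slowly to 2 in DMF at 4 °C with D‑proline (30 mol %). The List–Houk transition state gives the anti adduct methyl (3R,4S)-3-formyl-4-hydroxy-4-[3-methoxy-4-(triisopropylsilyloxy)phenyl]butanoate F1; D‑proline is needed because L‑proline gives the mirror‑image anti adduct. The crude aldehyde is oxidised at once (NaClO2, NaH2PO4, 2-methylbut-2-ene, t-BuOH/H2O, 0 °C) to (2R)-2-{(S)-hydroxy[3-methoxy-4-(triisopropylsilyloxy)phenyl]methyl}-4-methoxy-4-oxobutanoic acid F2. Warming F2 with catalytic PPTS in toluene closes the lactone and gives acid 11, where the route is rejoined; steps 2 to 4 are bypassed.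

Step 9 (enolate benzylation). Bromide 15 is a labile, electron‑rich benzylic halide, so the alkylation may be low‑yielding. The fallback sets out from lactone 13 and aldehyde 2 and replaces the halide by the stable aldehyde. Enolate 16 (LiN(SiMe3)2, THF, −78 °C) adds to 2 in an aldol reaction, again anti to the C4 and C5 substituents, to give (3S,4S,5S)-4-[(tert-butyldimethylsilyloxy)methyl]-3-{hydroxy[3-methoxy-4-(triisopropylsilyloxy)phenyl]methyl}-5-[3-methoxy-4-(triisopropylsilyloxy)phenyl]oxolan-2-one F3. The carbinol epimers are inconsequential, and the 3S label reflects only a priority change, not a different geometry. Treatment with 1,1'-thiocarbonyldiimidazole (ClCH2CH2Cl, 60 °C) gives O-{[(3S,4S,5S)-4-[(tert-butyldimethylsilyloxy)methyl]-5-[3-methoxy-4-(triisopropylsilyloxy)phenyl]-2-oxooxolan-3-yl][3-methoxy-4-(triisopropylsilyloxy)phenyl]methyl} 1H-imidazole-1-carbothioate F4. Barton–McCombie deoxygenation (Bu3SnH, AIBN, PhMe, 90 °C) then removes the benzylic oxygen and returns to lactone 17.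

Step 11 (selective tosylation and ring closure). Bis‑sulfonylation, or sulfonylation and ionisation of the benzylic carbinol, would erode the 2,3‑cis relationship. The fallback avoids the diol and sets out from lactone 17. Reduction with i-Bu2AlH (CH2Cl2, −78 °C) gives the lactol (3R,4S,5S)-4-[(tert-butyldimethylsilyloxy)methyl]-3-[3-methoxy-4-(triisopropylsilyloxy)benzyl]-5-[3-methoxy-4-(triisopropylsilyloxy)phenyl]oxolan-2-ol F5 as an anomer mixture. Deoxygenation through the oxocarbenium ion with Et3SiH and BF3·OEt2 (CH2Cl2, −78 °C, short contact, Et3N quench) gives tetrahydrofuran 20 directly, bypassing 18 and 19. The reaction must be kept cold and brief so that the Lewis acid does not ionise the benzylic C2–O bond.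

**Further compounds**
F1 | step 3 | methyl (3R,4S)-3-formyl-4-hydroxy-4-[3-methoxy-4-(triisopropylsilyloxy)phenyl]butanoate | COC(=O)C[C@@H](C=O)[C@H](O)c1ccc(O[Si](C(C)C)(C(C)C)C(C)C)c(OC)c1
F2 | step 3 | (2R)-2-{(S)-hydroxy[3-methoxy-4-(triisopropylsilyloxy)phenyl]methyl}-4-methoxy-4-oxobutanoic acid | COC(=O)C[C@@H](C(=O)O)[C@H](O)c1ccc(O[Si](C(C)C)(C(C)C)C(C)C)c(OC)c1
F3 | step 9 | (3S,4S,5S)-4-[(tert-butyldimethylsilyloxy)methyl]-3-{hydroxy[3-methoxy-4-(triisopropylsilyloxy)phenyl]methyl}-5-[3-methoxy-4-(triisopropylsilyloxy)phenyl]oxolan-2-one (carbinol epimers) | COc1cc(C(O)[C@H]2C(=O)O[C@H](c3ccc(O[Si](C(C)C)(C(C)C)C(C)C)c(OC)c3)[C@@H]2CO[Si](C)(C)C(C)(C)C)ccc1O[Si](C(C)C)(C(C)C)C(C)C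
F4 | step 9 | O-{[(3S,4S,5S)-4-[(tert-butyldimethylsilyloxy)methyl]-5-[3-methoxy-4-(triisopropylsilyloxy)phenyl]-2-oxooxolan-3-yl][3-methoxy-4-(triisopropylsilyloxy)phenyl]methyl} 1H-imidazole-1-carbothioate | COc1cc(C(OC(=S)n4ccnc4)[C@H]2C(=O)O[C@H](c3ccc(O[Si](C(C)C)(C(C)C)C(C)C)c(OC)c3)[C@@H]2CO[Si](C)(C)C(C)(C)C)ccc1O[Si](C(C)C)(C(C)C)C(C)C
F5 | step 11 | (3R,4S,5S)-4-[(tert-butyldimethylsilyloxy)methyl]-3-[3-methoxy-4-(triisopropylsilyloxy)benzyl]-5-[3-methoxy-4-(triisopropylsilyloxy)phenyl]oxolan-2-ol (anomer mixture) | COc1cc(C[C@H]2C(O)O[C@H](c3ccc(O[Si](C(C)C)(C(C)C)C(C)C)c(OC)c3)[C@@H]2CO[Si](C)(C)C(C)(C)C)ccc1O[Si](C(C)C)(C(C)C)C(C)C
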